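If each target costs two partner B, one through open intermediate and one through second intermediate, then the budget of partner B was what I had to reckon first.

all flasks: starting material 0.25 M

| flask | partner A | partner B | protic impurity | temperature | remark | time |
|---|---|---|---|---|---|---|
| maple | 0.20 M | 0.45 M | 0.075 M | 85 °C | run made earlier |  |
| summer | 0.200 M | 0.300 M | 0.0750 M | 85 °C |  | 30 min |
| midnight | 0.200 M | 0.300 M | 0.0750 M | −5 °C |  | 30 min |
| spring | 0.200 M | 0.300 M | 0.0750 M | 55 °C |  | 30 min |
| dusk | 0.200 M | 0.300 M | 0.0750 M | 25 °C |  | 30 min |

maple run (percent of the starting material charged): time / min: target / % = 0.667: 1.6; 2.00: 14.5; 3.00: 17.1; 5.00: 25.6; 6.00: 27.2; 10.0: 32.1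

(standard deviation of a reading: 1 percentage point)

- what may be going on: starting material + partner B -> open intermediate; partner B + protic impurity -> quenched reagent; partner B + partner A -> second intermediate; starting material -> decomposition product; open intermediate + second intermediate -> target; 2 second intermediate -> homo product
- the earlier runs do not show what temperature does; that part of a forecast is a guess

- which flask leads in amount of target, in percent of the starting material charged ("all alike" within 1.5 percentage points) (summer / midnight / spring / dusk / all alike)
- how much target is there at the end, in percent of the starting material charged: summer
- how much target is there at the end, in percent of the starting material charged: midnight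
- how much target is there at the end, in percent of the starting material charged: spring
- how much target is there at the end, in percent of the starting material charged: dusk

I counted in fractions of the starting material charge, with b for partner B and h for protic impurity. I assumed that protic impurity took its whole charge and that each remaining pair of partner B made one target:

C = (b − h)/2

Before working out C, I asked which inputs it needed. For summer, an error of 10 per cent in partner B would move C by 6 percentage points, in starting material by about 4.5 points, and in protic impurity by 1.5 points. Partner A does not enter C, since its fraction 0.800 is larger than C. Time does not enter C, but the maple readings at 85 °C showed how the approach went: maple gained 11 points from 2.00 min to 5.00 min, and 4.9 points from 6.00 min to 10.0 min. Temperature does not enter C either, and the earlier runs do not show what it does, so that part stayed a guess.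

For summer the reckoning was:

C = (1.20 − 0.300)/2 = 45.0%

This budget ceiling is the target fraction that partner B allows after protic impurity has taken its full charge. For maple the same reckoning gave 75.0%, and its last reading stood at 42.8% of that, still rising. Applied to summer, that share gave 19.3%, so I expected summer to end between this value and the ceiling.

The forecast said “Partner B is the limiting budget”, naming the limiting reagent. It gave 25% for summer, 18% for spring, 3% for dusk and 0.2% for midnight, with summer leading. Its summer value is a point inside my interval.

The flasks gave 25.9% in summer, 18.7% in spring, 3.38% in dusk and 0.0288% in midnight, so summer led and the forecast held.

    starting material + partner B → open intermediate (k = 0.00195 /M/s, Ea = 47.0 kJ/mol)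
    partner B + protic impurity → quenched reagent (k = 9.98 × 10⁻⁴ /M/s, Ea = 54.0 kJ/mol)
    partner B + partner A → second intermediate (k = 0.00552 /M/s, Ea = 47.0 kJ/mol)
    starting material → decomposition product (k = 2.71 × 10⁻⁷ /s, Ea = 98.0 kJ/mol)
    open intermediate + second intermediate → target (k = 7.94 × 10⁻⁴ /M/s, Ea = 51.0 kJ/mol)
    2 second intermediate → homo product (k = 6.19 × 10⁻⁴ /M/s, Ea = 53.0 kJ/mol)
    (constants at 25 °C)

At the start of summer, partner B went to second intermediate 2.3 times as fast as to open intermediate. At 30.0 min, summer held partner B 0%, homo product 0.0470 M, second intermediate 0.00291 M and open intermediate 17.9%, with target at 57.6% of the ceiling. The neighbour of summer with 0.42 M of starting material has 0.714 equiv of partner B and a ceiling of 26.8%, and it ended with target 16.9%.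

The numbers in the tables were computed on assumed constants; noise was put on by code.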